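The target is read as the (3R,4S)-trans-3,4-diarylchroman carrying a (3R)-isoflavan on the aryl ring at C4; the route below is a proposal and nothing in it has been run.

**Strategy.** Everything rests on disconnecting O1–C8a and C4a–C4 of the 4-aryl chroman: ring A (its benzo ring) becomes an aryne, and O1, C2, C3 and C4 come from a trans-2,3-diaryloxetane. C4 is benzylic to ring D (the aryl ring on C4), whose ortho-methoxy and para-oxygen stabilise a cation there, so the oxetane oxygen can add to 5-benzyloxy-3-bromobenzyne, the oxonium ylide can open, and the aryl anion next to bromine can close the pyran ring trans in one operation. The oxetane comes from an auxiliary-controlled anti-aldol between an arylacetyl oxazolidinone and the aldehyde of a preformed (R)-isoflavan; bromine and all benzyl groups leave in the last hydrogenolysis.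

Key step: step 18

Abbreviations used in names: ArA = 2-(benzyloxy)-4,5-dimethoxyphenyl; ArB = 4-(benzyloxy)-5-[(3R)-7-(benzyloxy)-3,4-dihydro-2H-chromen-3-yl]-2-methoxyphenyl; ArC = 2-(benzyloxy)-5-bromo-4-methoxyphenyl.

Assumption (chemistry): the facial sense of the iridium-catalysed hydrogenation (step 7) and of the MgCl2-catalysed aldol (step 15) is assigned by analogy with the accepted models; should a first batch show the opposite sense, the antipode of the ligand or of the auxiliary is used.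

**Route**

Step 1
Reactants: 1 5-bromo-2-hydroxy-4-methoxybenzaldehyde
Product: 2 2-(benzyloxy)-5-bromo-4-methoxybenzaldehyde
Conditions: BnBr, K2CO3, DMF, 60 °C
Reagents that add atoms: benzyl bromide BrCc1ccccc1
Why: Williamson O-alkylation of the phenoxide; benzyl is chosen because it is removed together with bromine in the last step.

Step 2
Reactants: 2 2-(benzyloxy)-5-bromo-4-methoxybenzaldehyde
Product: 4 ArC-acetonitrile, via N-formyl tosyl enamide 3 (not isolated)
Conditions: TosMIC, KOtBu, DME, −40 °C; then MeOH, reflux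
Reagents that add atoms: tosylmethyl isocyanide Cc1ccc(cc1)S(=O)(=O)C[N+]#[C-]
Why: van Leusen reductive cyanation: the TosMIC anion adds to the aldehyde, the oxazoline opens to enamide 3, and methanolysis expels formate and sulfinate to give the homologated nitrile.

Step 3
Reactants: 4 ArC-acetonitrile
Product: 5 ArC-acetic acid
Conditions: KOH, EtOH/H2O, reflux; then aq. HCl
Reagents that add atoms: water O
Why: Base hydrolysis of the nitrile to the carboxylate; aryl bromide and benzyl ether are inert to hydroxide.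

Step 4
Reactants: 5 ArC-acetic acid; 6 4-(benzyloxy)-2-hydroxybenzaldehyde
Product: 8 7-(benzyloxy)-3-ArC-2H-chromen-2-one, via aryl ester 7 (not isolated)
Conditions: Ac2O, Et3N, 120 °C
Reagents that add atoms: none
Why: Perkin–Oglialoro condensation: O-acylation of the salicylaldehyde through the mixed anhydride, intramolecular Knoevenagel-type aldol and dehydration give the 3-arylcoumarin.

Step 5
Reactants: 8 7-(benzyloxy)-3-ArC-2H-chromen-2-one
Product: 9 (2Z)-2-ArC-3-[4-(benzyloxy)-2-hydroxyphenyl]prop-2-en-1-ol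
Conditions: i-Bu2AlH (4 equiv), CH2Cl2, −78 to 0 °C; aqueous work-up
Reagents that add atoms: none
Why: 1,2-Hydride reduction of the lactone through the lactol and hydroxy enal gives the allylic alcohol, and the Z geometry is inherited from the ring.

Step 6
Reactants: 9 (2Z)-2-ArC-3-[4-(benzyloxy)-2-hydroxyphenyl]prop-2-en-1-ol
Product: 10 7-(benzyloxy)-3-ArC-2H-chromene
Conditions: PPh3, DIAD, THF, 0 °C
Reagents that add atoms: none
Why: Mitsunobu cyclodehydration (6-exo-tet attack of the phenol on the activated primary allylic alcohol) closes the 2H-chromene under neutral conditions that spare this acid-sensitive isoflav-3-ene.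

Step 7
Reactants: 10 7-(benzyloxy)-3-ArC-2H-chromene
Product: 11 (3R)-7-(benzyloxy)-3-ArC-3,4-dihydro-2H-chromene
Conditions: H2 (50 bar), [Ir(cod)(L)][B(C6H3(CF3)2)4] (1 mol %, L = (S)-4-tert-butyl-2-[2-(diphenylphosphanyl)phenyl]-4,5-dihydrooxazole), CH2Cl2, rt
Reagents that add atoms: none
Why: Iridium–phosphinooxazoline-catalysed asymmetric hydrogenation of the trisubstituted cyclic styrene, a reaction established for isoflav-3-enes; the ligand differentiates the alkene faces and should set C3 as R, while aryl bromide and benzyl ethers survive the homogeneous catalyst.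

Step 8
Reactants: 11 (3R)-7-(benzyloxy)-3-ArC-3,4-dihydro-2H-chromene
Product: 13 4-(benzyloxy)-5-[(3R)-7-(benzyloxy)-3,4-dihydro-2H-chromen-3-yl]-2-methoxybenzaldehyde, via aryllithium 12 (not isolated)
Conditions: n-BuLi, THF, −78 °C; then DMF; H2O
Reagents that add atoms: N,N-dimethylformamide CN(C)C=O
Why: Bromine–lithium exchange outruns any deprotonation at −78 °C and the aryllithium is formylated by DMF (Bouveault aldehyde synthesis), the stereocentre being remote and non-acidic.

Step 9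
Reactants: 14 2-hydroxy-4,5-dimethoxybenzaldehyde
Product: 15 2-(benzyloxy)-4,5-dimethoxybenzaldehyde
Conditions: BnBr, K2CO3, DMF, 60 °C
Reagents that add atoms: benzyl bromide BrCc1ccccc1
Why: Williamson O-alkylation of the phenoxide, as in step 1.

Step 10
Reactants: 15 2-(benzyloxy)-4,5-dimethoxybenzaldehyde
Product: 17 ArA-acetonitrile, via N-formyl tosyl enamide 16 (not isolated)
Conditions: TosMIC, KOtBu, DME, −40 °C; then MeOH, reflux
Reagents that add atoms: tosylmethyl isocyanide Cc1ccc(cc1)S(=O)(=O)C[N+]#[C-]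
Why: van Leusen reductive cyanation, as in step 2.

Step 11
Reactants: 17 ArA-acetonitrile
Product: 18 ArA-acetic acid
Conditions: KOH, EtOH/H2O, reflux; then aq. HCl
Reagents that add atoms: water O
Why: Base hydrolysis of the nitrile, as in step 3.

Step 12
Reactants: 18 ArA-acetic acid; 19 (R)-4-benzyl-1,3-oxazolidin-2-one
Product: 21 (4R)-4-benzyl-3-(ArA-acetyl)-1,3-oxazolidin-2-one, via mixed pivalic anhydride 20 (not isolated)
Conditions: PivCl, Et3N, THF, −20 °C; then 19, LiCl, rt
Reagents that add atoms: none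
Why: N-Acylation of the oxazolidinone by the mixed pivalic anhydride, with LiCl activating the auxiliary under mild amine base.

Step 13
Reactants: 22 4-(benzyloxy)phenol
Product: 23 4-(benzyloxy)-2,6-dibromophenol
Conditions: NBS (2 equiv), i-Pr2NH (cat.), CH2Cl2, 0 °C
Reagents that add atoms: N-bromosuccinimide O=C1CCC(=O)N1Br
Why: Amine-mediated ortho-selective electrophilic bromination: the free hydroxyl directs both bromines to its two ortho positions in preference to those next to the benzyl ether.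

Step 14
Reactants: 23 4-(benzyloxy)-2,6-dibromophenol
Product: 26 4-(benzyloxy)-2-bromo-6-(trimethylsilyl)phenyl trifluoromethanesulfonate, via silyl ether 24 (not isolated), via lithium phenoxide 25 (not isolated)
Conditions: HMDS, THF, reflux, evaporate; n-BuLi (1 equiv), THF, −100 to −78 °C; then Tf2O, −78 °C to rt
Reagents that add atoms: hexamethyldisilazane C[Si](C)(C)N[Si](C)(C)C; trifluoromethanesulfonic anhydride O=S(=O)(OS(=O)(=O)C(F)(F)F)C(F)(F)F
Why: O-Silylation, bromine–lithium exchange at one of the two equivalent bromines, retro-Brook 1,3-shift of silicon from oxygen to carbon and triflation of the phenoxide give the ortho-silylaryl triflate that stores the aryne with bromine beside the future triple bond.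

Step 15
Reactants: 21 (4R)-4-benzyl-3-(ArA-acetyl)-1,3-oxazolidin-2-one; 13 4-(benzyloxy)-5-[(3R)-7-(benzyloxy)-3,4-dihydro-2H-chromen-3-yl]-2-methoxybenzaldehyde
Product: 27 (4R)-4-benzyl-3-[(2S,3R)-2-ArA-3-ArB-3-(trimethylsilyloxy)propanoyl]-1,3-oxazolidin-2-one
Conditions: MgCl2 (20 mol %), Et3N, Me3SiCl, EtOAc, rt
Reagents that add atoms: chlorotrimethylsilane C[Si](C)(C)Cl
Why: MgCl2-catalysed soft-enolisation anti-aldol of an N-acyloxazolidinone with a non-enolisable aryl aldehyde: the magnesium-chelated Z-enolate should react on the face away from the auxiliary benzyl group through a boat-like transition state, setting C2 as S and the carbinol carbon anti to it, while silylation of the aldolate drives turnover.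

Step 16
Reactants: 27 (4R)-4-benzyl-3-[(2S,3R)-2-ArA-3-ArB-3-(trimethylsilyloxy)propanoyl]-1,3-oxazolidin-2-one
Product: 29 (1R,2R)-2-ArA-1-ArB-propane-1,3-diol, via silyl ether alcohol 28 (not isolated)
Conditions: LiBH4, MeOH (1 equiv), THF, 0 °C; then K2CO3 (cat.), MeOH, rt
Reagents that add atoms: none
Why: LiBH4 cleaves the imide reductively to the primary alcohol with release of the auxiliary and methanolysis then removes the silyl group; neither stereocentre can epimerise under these conditions.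

Step 17
Reactants: 29 (1R,2R)-2-ArA-1-ArB-propane-1,3-diol
Product: 31 (2R,3R)-3-ArA-2-ArB-oxetane, via monotosylate 30 (not isolated)
Conditions: TsCl (1.1 equiv), pyridine, CH2Cl2, 0 °C; then KOtBu, THF, 0 °C to rt
Reagents that add atoms: none
Why: Selective sulfonylation of the primary hydroxyl followed by intramolecular Williamson etherification (4-exo-tet) by the secondary alkoxide; no bond to a stereocentre is broken, so the anti-diol gives the trans-oxetane.

Step 18
Reactants: 31 (2R,3R)-3-ArA-2-ArB-oxetane; 26 4-(benzyloxy)-2-bromo-6-(trimethylsilyl)phenyl trifluoromethanesulfonate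
Product: 35 (3R,4R)-7-(benzyloxy)-5-bromo-3-ArA-4-ArB-3,4-dihydro-2H-chromene, via aryne 32 (not isolated), via oxonium ylide 33 (not isolated), via benzylic cation zwitterion 34 (not isolated)
Conditions: Bu4N[Ph3SiF2] (2.5 equiv), toluene, 50 °C, slow addition of 26 (2 equiv)
Reagents that add atoms: none
Why: Proposed new method: fluoride unmasks aryne 32 from 26, and the oxetane oxygen of 31 adds to the aryne carbon remote from bromine (the future C8a), because the C–Br bond makes that terminus the flatter, more electrophilic one and stabilises the developing anion at the neighbouring carbon (the future C4a); the resulting oxonium ylide 33 ionises at the oxetane C2–O bond to the 2,4-dioxygenated benzylic cation 34, which the aryl anion captures. The closest known reaction type is the insertion of arynes into the benzylic C–O bond of styrene oxides to give 2,3-dihydrobenzofurans, together with the three-component opening of cyclic ethers by arynes; toluene is used so that no C–H acid intercepts the aryl anion. The pyran ring is closed by ion-pair collapse that enlarges the four-membered ring to a six-membered one (6-exo-trig at the arylmethyl cation), a formal insertion of the aryne into the oxetane C2–O bond. C3 is carried unchanged from 31, and the new stereocentre C4 is controlled by C3, since both a least-motion collapse with retention from the trans-oxetane and attack on the free cation anti to the C3 aryl group lead to the trans chroman. The step needs regioselectivity on the aryne, secured by the bromine beside the triple bond (removed in step 19), and chemoselectivity for the oxetane oxygen over the aryl ether oxygens, secured by its higher Lewis basicity.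

Step 19
Reactants: 35 (3R,4R)-7-(benzyloxy)-5-bromo-3-ArA-4-ArB-3,4-dihydro-2H-chromene
Product: 36 (3R,4S)-3-(2-hydroxy-4,5-dimethoxyphenyl)-4-{4-hydroxy-5-[(3R)-7-hydroxy-3,4-dihydro-2H-chromen-3-yl]-2-methoxyphenyl}-3,4-dihydro-2H-chromen-7-ol
Conditions: H2 (1 atm), Pd/C, NaOAc, EtOAc/MeOH, rt
Reagents that add atoms: none
Why: Heterogeneous hydrogenolysis cleaves the four benzyl ethers and the aryl C–Br bond (NaOAc takes up HBr), while the chroman C–O bonds and the three stereocentres, none of which bears a benzylic heteroatom, are untouched; the C4 descriptor changes from R to S only because bromine is lost.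

**Compound list**

1 | 5-bromo-2-hydroxy-4-methoxybenzaldehyde | O=Cc1cc(Br)c(OC)cc1O | starting material
2 | 2-(benzyloxy)-5-bromo-4-methoxybenzaldehyde | O=Cc1cc(Br)c(OC)cc1OCc1ccccc1 | intermediate
3 | N-[2-ArC-1-(4-methylbenzenesulfonyl)ethenyl]formamide (potassium salt in the flask) | O=CNC(=Cc1cc(Br)c(OC)cc1OCc1ccccc1)S(=O)(=O)c1ccc(C)cc1 | intermediate
4 | [2-(benzyloxy)-5-bromo-4-methoxyphenyl]acetonitrile | N#CCc1cc(Br)c(OC)cc1OCc1ccccc1 | intermediate
5 | [2-(benzyloxy)-5-bromo-4-methoxyphenyl]acetic acid | OC(=O)Cc1cc(Br)c(OC)cc1OCc1ccccc1 | intermediate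
6 | 4-(benzyloxy)-2-hydroxybenzaldehyde | O=Cc1ccc(OCc2ccccc2)cc1O | starting material
7 | 5-(benzyloxy)-2-formylphenyl [2-(benzyloxy)-5-bromo-4-methoxyphenyl]acetate | O=Cc1ccc(OCc2ccccc2)cc1OC(=O)Cc1cc(Br)c(OC)cc1OCc1ccccc1 | intermediate
8 | 7-(benzyloxy)-3-[2-(benzyloxy)-5-bromo-4-methoxyphenyl]-2H-chromen-2-one | O=C1Oc2cc(OCc3ccccc3)ccc2C=C1c1cc(Br)c(OC)cc1OCc1ccccc1 | intermediate
9 | (2Z)-2-[2-(benzyloxy)-5-bromo-4-methoxyphenyl]-3-[4-(benzyloxy)-2-hydroxyphenyl]prop-2-en-1-ol | OC/C(c1cc(Br)c(OC)cc1OCc1ccccc1)=C\c1ccc(OCc2ccccc2)cc1O | intermediate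
10 | 7-(benzyloxy)-3-[2-(benzyloxy)-5-bromo-4-methoxyphenyl]-2H-chromene | COc1cc(OCc2ccccc2)c(cc1Br)C1=Cc2ccc(OCc3ccccc3)cc2OC1 | intermediate
11 | (3R)-7-(benzyloxy)-3-[2-(benzyloxy)-5-bromo-4-methoxyphenyl]-3,4-dihydro-2H-chromene | COc1cc(OCc2ccccc2)c(cc1Br)[C@@H]1COc2cc(OCc3ccccc3)ccc2C1 | intermediate
12 | {4-(benzyloxy)-5-[(3R)-7-(benzyloxy)-3,4-dihydro-2H-chromen-3-yl]-2-methoxyphenyl}lithium | COc1cc(OCc2ccccc2)c(cc1[Li])[C@@H]1COc2cc(OCc3ccccc3)ccc2C1 | intermediate
13 | 4-(benzyloxy)-5-[(3R)-7-(benzyloxy)-3,4-dihydro-2H-chromen-3-yl]-2-methoxybenzaldehyde | COc1cc(OCc2ccccc2)c(cc1C=O)[C@@H]1COc2cc(OCc3ccccc3)ccc2C1 | intermediate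
14 | 2-hydroxy-4,5-dimethoxybenzaldehyde | O=Cc1cc(OC)c(OC)cc1O | starting material
15 | 2-(benzyloxy)-4,5-dimethoxybenzaldehyde | O=Cc1cc(OC)c(OC)cc1OCc1ccccc1 | intermediate
16 | N-[2-ArA-1-(4-methylbenzenesulfonyl)ethenyl]formamide (potassium salt in the flask) | O=CNC(=Cc1cc(OC)c(OC)cc1OCc1ccccc1)S(=O)(=O)c1ccc(C)cc1 | intermediate
17 | [2-(benzyloxy)-4,5-dimethoxyphenyl]acetonitrile | N#CCc1cc(OC)c(OC)cc1OCc1ccccc1 | intermediate
18 | [2-(benzyloxy)-4,5-dimethoxyphenyl]acetic acid | OC(=O)Cc1cc(OC)c(OC)cc1OCc1ccccc1 | intermediate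
19 | (R)-4-benzyl-1,3-oxazolidin-2-one | O=C1OC[C@@H](Cc2ccccc2)N1 | starting material
20 | [2-(benzyloxy)-4,5-dimethoxyphenyl]acetic pivalic anhydride | CC(C)(C)C(=O)OC(=O)Cc1cc(OC)c(OC)cc1OCc1ccccc1 | intermediate
21 | (4R)-4-benzyl-3-{[2-(benzyloxy)-4,5-dimethoxyphenyl]acetyl}-1,3-oxazolidin-2-one | O=C1OC[C@@H](Cc2ccccc2)N1C(=O)Cc1cc(OC)c(OC)cc1OCc1ccccc1 | intermediate
22 | 4-(benzyloxy)phenol | Oc1ccc(OCc2ccccc2)cc1 | starting material
23 | 4-(benzyloxy)-2,6-dibromophenol | Oc1c(Br)cc(OCc2ccccc2)cc1Br | intermediate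
24 | [4-(benzyloxy)-2,6-dibromophenoxy]trimethylsilane | C[Si](C)(C)Oc1c(Br)cc(OCc2ccccc2)cc1Br | intermediate
25 | lithium 4-(benzyloxy)-2-bromo-6-(trimethylsilyl)phenolate | C[Si](C)(C)c1cc(OCc2ccccc2)cc(Br)c1O[Li] | intermediate
26 | 4-(benzyloxy)-2-bromo-6-(trimethylsilyl)phenyl trifluoromethanesulfonate | C[Si](C)(C)c1cc(OCc2ccccc2)cc(Br)c1OS(=O)(=O)C(F)(F)F | intermediate
27 | (4R)-4-benzyl-3-[(2S,3R)-2-ArA-3-ArB-3-(trimethylsilyloxy)propanoyl]-1,3-oxazolidin-2-one (anti) | O=C1OC[C@@H](Cc2ccccc2)N1C(=O)[C@@H](c1cc(OC)c(OC)cc1OCc1ccccc1)[C@@H](O[Si](C)(C)C)c1cc([C@@H]2COc3cc(OCc4ccccc4)ccc3C2)c(OCc2ccccc2)cc1OC | intermediate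
28 | (2R,3R)-2-ArA-3-ArB-3-(trimethylsilyloxy)propan-1-ol | OC[C@@H](c1cc(OC)c(OC)cc1OCc1ccccc1)[C@@H](O[Si](C)(C)C)c1cc([C@@H]2COc3cc(OCc4ccccc4)ccc3C2)c(OCc2ccccc2)cc1OC | intermediate
29 | (1R,2R)-2-ArA-1-ArB-propane-1,3-diol (anti) | OC[C@@H](c1cc(OC)c(OC)cc1OCc1ccccc1)[C@@H](O)c1cc([C@@H]2COc3cc(OCc4ccccc4)ccc3C2)c(OCc2ccccc2)cc1OC | intermediate
30 | (2R,3R)-2-ArA-3-ArB-3-hydroxypropyl 4-methylbenzenesulfonate | Cc1ccc(cc1)S(=O)(=O)OC[C@@H](c1cc(OC)c(OC)cc1OCc1ccccc1)[C@@H](O)c1cc([C@@H]2COc3cc(OCc4ccccc4)ccc3C2)c(OCc2ccccc2)cc1OC | intermediate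
31 | (2R,3R)-3-ArA-2-ArB-oxetane (trans) | C1[C@@H](c2cc(OC)c(OC)cc2OCc2ccccc2)[C@@H](O1)c1cc([C@@H]2COc3cc(OCc4ccccc4)ccc3C2)c(OCc2ccccc2)cc1OC | intermediate
32 | 5-(benzyloxy)-3-bromobenzyne (5-(benzyloxy)-3-bromo-1,2-didehydrobenzene) | C1#CC(Br)=CC(OCc2ccccc2)=C1 | intermediate
33 | (2R,3R)-3-ArA-2-ArB-1-[5-(benzyloxy)-3-bromophenyl]oxetan-1-ium with the carbanion at the ring carbon between the oxygen-bearing and the bromine-bearing carbon | C1[C@@H](c2cc(OC)c(OC)cc2OCc2ccccc2)[C@@H]([O+]1c1cc(OCc2ccccc2)cc(Br)[c-]1)c1cc([C@@H]2COc3cc(OCc4ccccc4)ccc3C2)c(OCc2ccccc2)cc1OC | intermediate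
34 | ring-opened zwitterion: (2R)-2-ArA-1-ArB-propan-1-ylium carrying at C3 the 5-(benzyloxy)-3-bromophenoxy group with the carbanion ortho to oxygen and bromine | [c-]1c(Br)cc(OCc2ccccc2)cc1OC[C@@H](c1cc(OC)c(OC)cc1OCc1ccccc1)[CH+]c1cc([C@@H]2COc3cc(OCc4ccccc4)ccc3C2)c(OCc2ccccc2)cc1OC | intermediate
35 | (3R,4R)-7-(benzyloxy)-5-bromo-3-ArA-4-ArB-3,4-dihydro-2H-chromene (trans) | COc1cc(OCc2ccccc2)c(cc1OC)[C@@H]1COc2cc(OCc3ccccc3)cc(Br)c2[C@H]1c1cc([C@@H]2COc3cc(OCc4ccccc4)ccc3C2)c(OCc2ccccc2)cc1OC | intermediate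
36 | (3R,4S)-3-(2-hydroxy-4,5-dimethoxyphenyl)-4-{4-hydroxy-5-[(3R)-7-hydroxy-3,4-dihydro-2H-chromen-3-yl]-2-methoxyphenyl}-3,4-dihydro-2H-chromen-7-ol | COc1cc(O)c([C@@H]2COc3cc(O)ccc3[C@H]2c2cc([C@@H]3COc4cc(O)ccc4C3)c(O)cc2OC)cc1OC | target

**Count and risks**

Total step count: 19. Longest linear sequence: 13 steps (steps 1–8, then 15–19).

Steps most likely to fail:

1. Step 18 (proposed new method). The aryl anion of ylide 33 may be intercepted (protonation, or loss of the neighbouring bromide) before the C–C bond forms, the aryne may be consumed at an aryl ether oxygen, or trans control at C4 may be incomplete. Fallback with known chemistry, setting out from diol 29: Mitsunobu etherification of the primary hydroxyl (PPh3, DIAD, THF) with commercial 3-(benzyloxy)phenol should give (1R,2R)-3-[3-(benzyloxy)phenoxy]-2-ArA-1-ArB-propan-1-ol F1. BF3·OEt2 in CH2Cl2 at −40 °C then ionises the benzylic alcohol, and intramolecular Friedel–Crafts alkylation para to the benzyloxy group and anti to the C3 aryl group should give bromine-free (3R,4S)-7-(benzyloxy)-3-ArA-4-ArB-3,4-dihydro-2H-chromene F2. Under the conditions of step 19, F2 comes back to the route at 36.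

2. Step 17. Grob-type fragmentation of the benzylic alkoxide (back to aldehyde 13 and a styrene) or E2 elimination of the tosylate may outrun the 4-exo-tet closure. Fallback, setting out from diol 29: the oxetane is bypassed and the two bonds are made in two stages. The primary hydroxyl is O-arylated by aryne 32 (26, CsF, MeCN, rt; aryne O–H insertion, oxygen bonding remote from bromine) to give (1R,2R)-3-[3-(benzyloxy)-5-bromophenoxy]-2-ArA-1-ArB-propan-1-ol F3. BF3·OEt2, CH2Cl2, −40 °C then closes the chroman by Friedel–Crafts alkylation at the position para to benzyloxy and next to bromine, coming back to the route at 35.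

3. Step 15. Addition to the electron-rich, hindered aldehyde may be sluggish, and reversible aldolisation or epimerisation of the acidic aryl-bearing centre may erode facial and anti selectivity. Fallback, setting out from acid 18 and aldehyde 13:
   - Acid 18 is coupled as in step 12 with commercial (S)-4-benzyl-1,3-oxazolidin-2-one to give (4S)-4-benzyl-3-(ArA-acetyl)-1,3-oxazolidin-2-one F4.
   - The boron-mediated syn-aldol (Bu2BOTf, i-Pr2NEt, CH2Cl2, −78 °C, then 13; Z-enolate, closed chair transition state) should give (4S)-4-benzyl-3-[(2S,3S)-2-ArA-3-ArB-3-hydroxypropanoyl]-1,3-oxazolidin-2-one F5, with the same configuration at the aryl-bearing carbon as in 27.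
   - LiBH4 gives (1S,2R)-2-ArA-1-ArB-propane-1,3-diol F6, the C1 epimer of 29.
   - Because the benzylic centre is ionised in the ring closure, F6 is O-arylated with 26/CsF to (1S,2R)-3-[3-(benzyloxy)-5-bromophenoxy]-2-ArA-1-ArB-propan-1-ol F7 and closed with BF3·OEt2 as above, coming back to the route at 35.

Further compounds
F1 | step 18 | (1R,2R)-3-[3-(benzyloxy)phenoxy]-2-ArA-1-ArB-propan-1-ol | C(Oc1cccc(OCc2ccccc2)c1)[C@@H](c1cc(OC)c(OC)cc1OCc1ccccc1)[C@@H](O)c1cc([C@@H]2COc3cc(OCc4ccccc4)ccc3C2)c(OCc2ccccc2)cc1OC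
F2 | step 18 | (3R,4S)-7-(benzyloxy)-3-ArA-4-ArB-3,4-dihydro-2H-chromene | COc1cc(OCc2ccccc2)c(cc1OC)[C@@H]1COc2cc(OCc3ccccc3)ccc2[C@H]1c1cc([C@@H]2COc3cc(OCc4ccccc4)ccc3C2)c(OCc2ccccc2)cc1OC
F3 | step 17 | (1R,2R)-3-[3-(benzyloxy)-5-bromophenoxy]-2-ArA-1-ArB-propan-1-ol | C(Oc1cc(Br)cc(OCc2ccccc2)c1)[C@@H](c1cc(OC)c(OC)cc1OCc1ccccc1)[C@@H](O)c1cc([C@@H]2COc3cc(OCc4ccccc4)ccc3C2)c(OCc2ccccc2)cc1OC
F4 | step 15 | (4S)-4-benzyl-3-{[2-(benzyloxy)-4,5-dimethoxyphenyl]acetyl}-1,3-oxazolidin-2-one | O=C1OC[C@H](Cc2ccccc2)N1C(=O)Cc1cc(OC)c(OC)cc1OCc1ccccc1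
F5 | step 15 | (4S)-4-benzyl-3-[(2S,3S)-2-ArA-3-ArB-3-hydroxypropanoyl]-1,3-oxazolidin-2-one (syn) | O=C1OC[C@H](Cc2ccccc2)N1C(=O)[C@@H](c1cc(OC)c(OC)cc1OCc1ccccc1)[C@H](O)c1cc([C@@H]2COc3cc(OCc4ccccc4)ccc3C2)c(OCc2ccccc2)cc1OC
F6 | step 15 | (1S,2R)-2-ArA-1-ArB-propane-1,3-diol (syn) | OC[C@@H](c1cc(OC)c(OC)cc1OCc1ccccc1)[C@H](O)c1cc([C@@H]2COc3cc(OCc4ccccc4)ccc3C2)c(OCc2ccccc2)cc1OC
F7 | step 15 | (1S,2R)-3-[3-(benzyloxy)-5-bromophenoxy]-2-ArA-1-ArB-propan-1-ol | C(Oc1cc(Br)cc(OCc2ccccc2)c1)[C@@H](c1cc(OC)c(OC)cc1OCc1ccccc1)[C@H](O)c1cc([C@@H]2COc3cc(OCc4ccccc4)ccc3C2)c(OCc2ccccc2)cc1OC
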